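Time is the thing to watch in these flasks: you are asked what stands after 8.0 h, and the beta run shows target arriving late.

| flask | substrate | gas | temperature | remark | time |
|---|---|---|---|---|---|
| alpha | 0.28 M | 200 mM (held) | 50 °C | run made earlier |  |
| beta | 0.43 M | 200 mM (held) | 62 °C | run made earlier |  |
| ash | 0.57 M | 200 mM (held) |  | at 55 °C until 2.5 h, from then on at 70 °C | 8.0 h |
| birch | 0.57 M | 200 mM (held) | 55 °C |  | 8.0 h |
| oak | 0.57 M | 200 mM (held) | 70 °C |  | 8.0 h |

| alpha: time / h | alpha: target / % | beta: time / h | beta: target / % |
|---|---|---|---|
| 0.417 | 0.5 | 0.417 | 0.6 |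
| 0.667 | 1.3 | 1.33 | 0 |
| 1.33 | 1.1 | 2.00 | 1.3 |
| 2.50 | 0.7 | 3.00 | 1.6 |
| 5.00 | 0.4 | 5.00 | 4.1 |

(readings scatter by 0.5 percentage points)

- the numbers in the tables scatter with a standard deviation of 0.5 percentage points
- at the start none of the gas is in solution

- the flask that comes out highest in amount of target, in percent of the substrate charged, or "all alike" when all lie within 1.5 percentage points (ash / birch / oak / all alike)
- target at the end, in percent of the substrate charged, ash
- target at the end, in percent of the substrate charged, birch
- target at the end, in percent of the substrate charged, oak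

Take the run in slow motion. In the first instants gas begins to enter the solution, and beta reads 0.6% of target at 0.417 h, no clear signal against a scatter of 0.5 percentage points. In the middle, beta climbs from 1.6% at 3.00 h to 4.1% at 5.00 h. That gives 1.47 h as the doubling time, the hours target needs to double while it grows. It is a rough reading: a scatter of 0.5 points stands against a lower value of 1.6%. Alpha, colder and thinner, shows no lasting growth and ends at 0.4%.

Now the end. At beta's pace, the 3.00 h from beta's last reading to 8.0 h hold 2.04 doublings, a factor of 4.11. Taking that last reading as the seed, my own reckoning gives 16.8%. Oak is hotter and richer than beta, so I expect oak at that figure or above it, though target cannot pass the charge. Ash has 5.50 h at the higher temperature, less time there than oak, so I put ash below oak. Birch is colder than beta, and I expect a few percent there.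

The forecast names oak as highest, with ash at 12% (6% to 22%), birch at 3.5% (1% to 7%) and oak at 16% (7% to 30%). Its ground is “Formation therefore looks strongly temperature-dependent”. My oak figure stands above its value.

The flasks give 53.3% in oak, 48.0% in ash and 6.03% in birch, so oak comes out highest, and oak lies above my figure.

    substrate + reagent + by-product → target + 2 by-product (k = 0.00680 M⁻² s⁻¹, Ea = 72.0 kJ mol⁻¹)
    substrate + reagent → target + by-product (k = 8.40 × 10⁻⁶ M⁻¹ s⁻¹, Ea = 105 kJ mol⁻¹)
    gas ⇌ reagent, rate k3*(csat - [reagent]) (kL = 0.0730 s⁻¹)
    substrate ⇌ dormant form (K = 0.940, k = 1.40 × 10⁻⁴ s⁻¹, Ea = 94.0 kJ mol⁻¹, ΔH = −68.0 kJ mol⁻¹)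
    target ⇌ isomer of the product (K = 0.740, k = 0.00250 s⁻¹, Ea = 105 kJ mol⁻¹, ΔH = −47.0 kJ mol⁻¹)
    (constants at 70 °C)

In birch, half of the turnover up to 8.0 h of the making of target from substrate, reagent and by-product is done by 6.29 h. Birch's target goes from 1.05% at 4.00 h to 6.03% at 8.00 h, a doubling time of 1.59 h, beside the 1.47 h read in beta.

Read birch at 20 h instead: the doubling time read in beta allows 8.16 more doublings, a factor of 283 on 6.03%, which the charge cannot hold. That neighbour flask shows 21.1% target, with 3.51% substrate, 32.2% isomer of the product and 43.2% dormant form.

The earlier runs and the new flask were generated by integration with constants of no real substance; scatter was added.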